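## Structural features

The target is a 6-methoxy-2,8-dimethyl-2H-chromene (benzene ring A, pyran ring B) whose fully substituted C2 (R) carries a methyl group and a CH2–C(=O)–CH2 bridge ending on C1' of a cyclopentane (ring C). C1' and C2' are adjacent quaternary stereocentres (both S) with cis methyl groups, and C2' carries a (Z)-4-hydroxy-4-methylpent-2-enoyl group, so the bridge ketone and the enone carbonyl are 1,5-related. C2 and the C1'/C2' pair are too far apart to influence each other, so two enantiopure halves must be joined. Fragile groups are the (Z)-γ-hydroxy enone (isomerisation, hemiketal formation, over-reduction), the β-aryloxy ketone (base opens the pyran by elimination of the phenoxide), the 1,5-diketone (intramolecular aldol or Michael reaction), the styrenic C3=C4 bond and the tertiary allylic aryl ether at C2 (acid). The real difficulty is the pair of contiguous quaternary carbons of ring C in one absolute configuration, together with the order in which the two carbonyl groups and the cis-enone are unveiled. The key step exploits the aryl ether bond O1–C8a of ring B: C2, with methyl, oxygen, CH2 and the sp2 carbon C3, has the substitution pattern of citramalic acid, so the ring can be closed at the aryl–oxygen bond while C2 stays untouched.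

## Logic of the disconnections

42 to 41. No skeletal bond is cut; the cis double bond of the enone is traced back to a triple bond. The most labile function is made last, so every earlier step handles a robust alkyne. The forward step must deliver one equivalent of hydrogen syn, spare the C3=C4 bond of ring B and stop before the enone is reduced.

41 to 40, then 40 to 37 and 38. The bridge ketone is taken back to a carbinol, and the bond between the C2' carbonyl carbon and the alkyne carbon is cut. In 37 the C2' carbonyl is a lactone carbonyl and the bridge oxygen is its alkoxy part, so one acetylide addition frees both, and a keto aldehyde that could cyclise by aldol reaction never exists. Five carbons arrive in one step without a protecting group. The forward step needs a single addition to a carbonyl flanked by two quaternary carbons and a base-free oxidation afterwards.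

37 to 35 to 34. Only C–O bonds change: the δ-lactone comes from a 1,5-diol by oxidative lactonisation and the diol from a silyl ether. The primary neopentyl alcohol must be oxidised before the secondary one.

34 to 17 and 32. The bond between the carbinol carbon and the CH2 group on C1' is cut. It is the only bond of the bridge that can be made with the oxygenated carbon as electrophile; the reverse polarity would place a carbanion β to the aryloxy group, which would be expelled. The cut gives two enantiopure halves of similar size. It demands a neopentyl organometallic that adds to a β-aryloxy aldehyde faster than it enolises it.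

17 to 16 to 15. Oxidation level and protecting group only; the aldehyde is made just before use because base would open ring B.

15 to 14. The aryl–oxygen bond O1–C8a is cut. It is the one bond of ring B whose formation leaves all four bonds of C2 alone, so C2 becomes a spectator from the chiral pool. Ring B is reduced to an acyclic (Z)-styrenyl tertiary alcohol. The forward step needs C–O coupling at a bromide flanked by methyl and vinyl, a (Z)-alkene and no acid.

14 to 13, then 13 to 8 and 12. The (Z)-alkene is traced to an alkyne and the C4–C4a bond is cut. The arene separates from a five-carbon alkynol. The coupling must take iodine and leave bromine, and the semireduction must not remove bromine.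

12 to 10 to 9. The C–Br and C–I bonds are cut. The amino group of 9 directs iodine to the future C4a and is then itself replaced by bromine at the future C8a, so the substitution pattern follows from a commercial aniline.

8 to 5 and 6. The triple bond is cut between its two carbons; the terminal carbon (future C4) comes from 6 by one-carbon homologation of a latent aldehyde. The α-hydroxy aldehyde must be released only in the flask.

5 to 4 to 3 to 2 to 1. Functional group changes only. The carboxyl next to the carbinol becomes the masked aldehyde, the CH2CO2H arm becomes the silyloxyethyl chain, and the acetonide tells the two carboxyl groups apart.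

32 to 31 to 30 to 28. C–I goes back to C–O. Lactone 28 is opened by hydrolysis and silylation and not by reduction, because reduction would give a meso diol and erase the difference between the two arms.

28 to 26 and 23 to 21. The two ring–methyl bonds are cut one at a time. A five–five bicyclic lactone can only be cis-fused, so each enolate methylation must put its methyl in the angular position; the cis relationship follows from ring strain, not from reagent control. Each methylation needs the carbonyl on its own arm, hence the transposition 23 to 24 to 26 in between.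

21 to 19 to 18. The absolute configuration is traced to the desymmetrisation of meso anhydride 18; every later centre of ring C is relayed from it.

## Other disconnections considered

All three alternatives address ring C; any of them could in principle replace steps 13 to 21 while the chromene half stays.

Alternative 1: The cut removes both ring–methyl bonds (C1'–CH3 and C2'–CH3) and returns them as the two C–CH2 bonds of a thiolane. In the forward step the parent thiocarbonyl ylide A3, released from A2 by fluoride-induced desilylation, would add across the tetrasubstituted C1'=C2' bond of the chiral unsaturated lactone A1 to give A4, and reductive desulfurisation would unveil the methyl groups. In its favour, one suprafacial cycloaddition makes both quaternary centres and their cis relationship is a geometric necessity. A4 is also a δ-lactone of the same type as 37, so the acetylide opening of step 25 would apply. Against it here, the dipolarophile is tetrasubstituted and activated by one carbonyl only, and face selection rests on one remote methyl group. Desulfurisation with nickel would not spare the C3=C4 bond of ring B, so it must precede fragment union. The carbinol carbon of A4 bears a methyl group, so the bridge would emerge as a methyl ketone whose methyl carbon must still be bonded to C2, and ring B would then have to be built without the control that 1 provides. On structure the alternative meets the contiguous quaternary carbons more directly than the chosen plan, which needs two methylations and a lactone transposition; on this point it is the better. On mechanism a concerted cycloaddition and an enforced cis ring fusion are equal guarantees of the cis-dimethyl relationship. On step economy ring C would be shorter than steps 13 to 21, but the gain is lost at C2, where the chosen plan is stronger.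

Alternative 2: The cut is at C1'–CH2 and C2'–CHO. In the forward step irradiation of the chiral spiro dioxinone A5 with A6 would form both bonds in a cis-fused cyclobutane, and methanolysis in the same flask would open it by retro-aldol cleavage to A7. In its favour, A6 already holds both methyl groups on one double bond, so neither quaternary centre is made by alkylation. The alkene is symmetrical, so no regiochemical question arises, and the two arms emerge differentiated in one operation. In step economy for ring C this is better than the nine steps to 32. Against it here, the absolute configuration depends on how well the auxiliary shields one face of an excited enone toward a tetrasubstituted alkene. The arm on C1' is CH2CO2Me, whose ester carbon is the future bridge carbonyl. Joining it to a finished chromene would need a carbanion on the CH2 next to C2, which would expel the aryloxide, so A7 would need a different chromene construction or a one-carbon degradation to an iodide of the type of 32. On structure it equals alternative 1 and is better than the chosen plan in directness. On mechanism an auxiliary-controlled excited-state reaction is less predictable than the ground-state, ring-enforced methylations of steps 15 and 18. Overall step count would be about equal once the one-carbon correction is counted.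

Alternative 3: The cut is the ring bond C1'–C2'. In the forward step the bulky aluminium Lewis acid A9 would open epoxide A8 at its methyl-bearing carbon, and the adjacent quaternary ring carbon would migrate to it, contracting the six-membered ring and leaving aldehyde A10. In its favour, only one quaternary centre must exist beforehand and the second is made stereospecifically by migration anti to the leaving oxygen. The aldehyde on C2' arrives at the oxidation level needed for alkynylation, which is better than the chosen plan, where that carbon is carried as a protected alcohol and oxidised late. Against it here, A8 needs an enantiopure quaternary centre and an epoxide on a defined face of an alkene whose neighbours (methyl and silyloxyethyl) differ little in size. Hydride shift to a ketone competes with ring contraction, and the two-carbon arm on C1' raises the same polarity problem at the union as in alternative 2. On structure it attacks the C1'–C2' bond itself. On mechanism a stereospecific 1,2-shift is the equal of ring-fusion control but asks more of the precursor. On step economy no gain over steps 13 to 21 is expected once A8 is counted.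

Key step: step 10

Assumption: quinidine is taken to deliver the (1R,2S)-hemiester 19; if the sense of induction is the opposite, quinine is used and nothing else changes.
Assumption: 42 is drawn as the open (Z)-hydroxy enone; its cyclic hemiketal tautomer is regarded as the same compound in equilibrium.

Step 1
Reactants: 1 (R)-citramalic acid
Product: 2 2-[(4R)-2,2,4-trimethyl-5-oxo-1,3-dioxolan-4-yl]acetic acid
Conditions: Me2C(OMe)2, TsOH·H2O (cat.), acetone, rt
Reagents that add atoms: 2,2-dimethoxypropane, COC(C)(C)OC
Why: Acid-catalysed acetonide formation ties the α-hydroxy acid unit into the five-membered dioxolanone and leaves only the CH2CO2H arm free; the quaternary stereocentre is not touched.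

Step 2
Reactants: 2 2-[(4R)-2,2,4-trimethyl-5-oxo-1,3-dioxolan-4-yl]acetic acid
Product: 3 (5R)-5-(2-hydroxyethyl)-2,2,5-trimethyl-1,3-dioxolan-4-one
Conditions: BH3·SMe2, THF, 0 °C to rt; MeOH quench
Reagents that add atoms: none
Why: Chemoselective borane reduction: the free carboxylic acid reacts much faster than the ester-type carbonyl of the dioxolanone. 3 is silylated without delay because it can translactonise to a butyrolactone.

Step 3
Reactants: 3 (5R)-5-(2-hydroxyethyl)-2,2,5-trimethyl-1,3-dioxolan-4-one
Product: 4 (5R)-2,2,5-trimethyl-5-{2-[(triisopropylsilyl)oxy]ethyl}-1,3-dioxolan-4-one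
Conditions: i-Pr3SiCl, imidazole, DMF, 0 °C to rt
Reagents that add atoms: chlorotri(propan-2-yl)silane, CC(C)[Si](Cl)(C(C)C)C(C)C
Why: Standard silylation of a primary alcohol; the bulky silyl ether is chosen to survive K2CO3/MeOH, amine bases and Cs2CO3 at 70 °C in steps 5 to 10.

Step 4
Reactants: 4 (5R)-2,2,5-trimethyl-5-{2-[(triisopropylsilyl)oxy]ethyl}-1,3-dioxolan-4-one
Product: 5 (5R)-2,2,5-trimethyl-5-{2-[(triisopropylsilyl)oxy]ethyl}-1,3-dioxolan-4-ol (both C4 epimers)
Conditions: i-Bu2AlH (1.1 equiv), CH2Cl2, −78 °C; aq. potassium sodium tartrate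
Reagents that add atoms: none
Why: Low-temperature hydride reduction of a dioxolanone stops at the tetrahedral aluminate, so the product is the lactol, a masked α-hydroxy aldehyde, and not a free aldehyde. The α-carbon is quaternary and cannot epimerise.

Step 5
Reactants: 5 (5R)-2,2,5-trimethyl-5-{2-[(triisopropylsilyl)oxy]ethyl}-1,3-dioxolan-4-ol; 6 dimethyl (1-diazo-2-oxopropyl)phosphonate
Product: 8 (3R)-3-methyl-5-[(triisopropylsilyl)oxy]pent-1-yn-3-ol, via hydroxy aldehyde 7 (not isolated)
Conditions: K2CO3, MeOH, 0 °C to rt
Reagents that add atoms: none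
Why: Ohira–Bestmann homologation: methanolysis of 6 gives the diazomethylphosphonate anion, the lactol opens with loss of acetone to 7, and olefination, loss of N2 and 1,2-shift give the terminal alkyne. The stereocentre has no α-hydrogen and is carried through unchanged.

Step 6
Reactants: 9 4-methoxy-2-methylaniline
Product: 10 2-iodo-4-methoxy-6-methylaniline
Conditions: BnMe3N+ ICl2−, CaCO3, CH2Cl2/MeOH, rt
Reagents that add atoms: benzyltrimethylammonium dichloroiodate, C[N+](C)(C)Cc1ccccc1.Cl[I-]Cl
Why: Electrophilic aromatic iodination directed by the amino group to its only free ortho position (para is blocked by OMe). The mild reagent with CaCO3 limits oxidation of the electron-rich aniline.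

Step 7
Reactants: 10 2-iodo-4-methoxy-6-methylaniline
Product: 12 1-bromo-2-iodo-4-methoxy-6-methylbenzene, via diazonium bromide 11 (not isolated)
Conditions: NaNO2, 48% aq. HBr, 0 °C; then CuBr (0.2 equiv), 48% aq. HBr, 0 to 60 °C
Reagents that add atoms: hydrogen bromide, Br
Why: Sandmeyer bromination replaces NH2 by Br at the carbon flanked by methyl and iodine. Iodine then sits at the future C4a and bromine at the future C8a.

Step 8
Reactants: 8 (3R)-3-methyl-5-[(triisopropylsilyl)oxy]pent-1-yn-3-ol; 12 1-bromo-2-iodo-4-methoxy-6-methylbenzene
Product: 13 (3R)-1-(2-bromo-5-methoxy-3-methylphenyl)-3-methyl-5-[(triisopropylsilyl)oxy]pent-1-yn-3-ol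
Conditions: PdCl2(PPh3)2 (2 mol%), CuI (4 mol%), Et3N, THF, rt
Reagents that add atoms: none
Why: Sonogashira coupling; zerovalent palladium inserts into C–I far faster than into the neighbouring C–Br at room temperature, so only the C4–C4a bond forms and the bromide is kept for step 10.

Step 9
Reactants: 13 (3R)-1-(2-bromo-5-methoxy-3-methylphenyl)-3-methyl-5-[(triisopropylsilyl)oxy]pent-1-yn-3-ol
Product: 14 (1Z,3R)-1-(2-bromo-5-methoxy-3-methylphenyl)-3-methyl-5-[(triisopropylsilyl)oxy]pent-1-en-3-ol
Conditions: H2 (1 atm), Pd/CaCO3 poisoned with Pb(OAc)2 (Lindlar catalyst), quinoline, EtOAc, rt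
Reagents that add atoms: none
Why: Lindlar semihydrogenation delivers both hydrogens syn from the catalyst surface and fixes the (Z)-alkene that the ring closure needs. The poisoned catalyst should leave the aryl bromide and stop at the alkene.

Step 10
Reactants: 14 (1Z,3R)-1-(2-bromo-5-methoxy-3-methylphenyl)-3-methyl-5-[(triisopropylsilyl)oxy]pent-1-en-3-ol
Product: 15 (2R)-6-methoxy-2,8-dimethyl-2-{2-[(triisopropylsilyl)oxy]ethyl}-2H-chromene
Conditions: Pd(OAc)2 (5 mol%), 2-(di-tert-butylphosphino)-1,1'-binaphthyl (6 mol%), Cs2CO3 (1.5 equiv), toluene, 70 °C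
Reagents that add atoms: none
Why: Pd(OAc)2 is reduced in the flask to a zerovalent palladium–monophosphine complex, which undergoes oxidative addition into the hindered C–Br bond. Cs2CO3 deprotonates the tertiary hydroxyl and bromide is displaced, giving an aryl(alkoxo)palladium chelate that is a seven-membered oxapalladacycle (Pd, C8a, C4a, C4, C3, C2, O), not a six-membered one; C–O reductive elimination from it forms O1–C8a. The closest known reaction type is the palladium-catalysed intramolecular O-arylation of alcohols with aryl halides under bulky, electron-rich biaryl dialkylphosphines, which is established for tertiary alcohols. The six-membered pyran ring is closed by this reductive elimination, formally an exo attack of oxygen on the aromatic carbon. No stereocentre is created; C2 (R) comes from 1 and none of its bonds is made or broken, so it cannot be scrambled. The step needs C–O reductive elimination to win over β-hydride elimination and over reduction of the C–Br bond: a tertiary alkoxide has no hydrogen on the carbinol carbon, and the bulky ligand speeds reductive elimination. It needs the (Z)-geometry from step 9, which holds oxygen within reach of palladium, and the silyl ether leaves the tertiary alkoxide as the only oxygen that can bind the metal. The weak carbonate base and the absence of acid avoid ionisation of the tertiary allylic alcohol.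

Step 11
Reactants: 15 (2R)-6-methoxy-2,8-dimethyl-2-{2-[(triisopropylsilyl)oxy]ethyl}-2H-chromene
Product: 16 2-[(2R)-6-methoxy-2,8-dimethyl-2H-chromen-2-yl]ethanol
Conditions: Bu4NF, THF, 0 °C to rt
Reagents that add atoms: none
Why: Fluoride cleaves the Si–O bond of the primary silyl ether (desilylation); the chromene and the tertiary aryl ether are inert to fluoride.

Step 12
Reactants: 16 2-[(2R)-6-methoxy-2,8-dimethyl-2H-chromen-2-yl]ethanol
Product: 17 2-[(2R)-6-methoxy-2,8-dimethyl-2H-chromen-2-yl]acetaldehyde
Conditions: Dess–Martin periodinane, NaHCO3, CH2Cl2, 0 °C to rt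
Reagents that add atoms: none
Why: Dess–Martin oxidation under buffered, non-basic conditions gives the β-aryloxy aldehyde without enolisation, which would open the pyran ring by elimination of the phenoxide. 17 is used directly.

Step 13
Reactants: 18 cis-cyclopentane-1,2-dicarboxylic anhydride (meso)
Product: 19 (1R,2S)-2-(methoxycarbonyl)cyclopentane-1-carboxylic acid
Conditions: MeOH (3 equiv), quinidine (1.1 equiv), toluene, −55 °C; aq. HCl work-up
Reagents that add atoms: methanol, CO
Why: Cinchona alkaloid-mediated desymmetrising methanolysis of a meso anhydride: the alkaloid acts as a chiral general base and directs methanol to one of the two enantiotopic carbonyl groups, which sets both stereocentres at once. The alkaloid is recovered by acid extraction.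

Step 14
Reactants: 19 (1R,2S)-2-(methoxycarbonyl)cyclopentane-1-carboxylic acid
Product: 21 (1S,5R)-3-oxabicyclo[3.3.0]octan-2-one, via hydroxy ester 20 (not isolated)
Conditions: BH3·SMe2, THF, −10 °C to rt; MeOH; then TsOH (cat.), toluene, rt
Reagents that add atoms: none
Why: Borane reduces the carboxylic acid in the presence of the methyl ester, and the cis hydroxy ester lactonises under acid catalysis. The carbonyl therefore ends on the carbon that becomes C2'.

Step 15
Reactants: 21 (1S,5R)-3-oxabicyclo[3.3.0]octan-2-one
Product: 23 (1S,5R)-1-methyl-3-oxabicyclo[3.3.0]octan-2-one, via lithium enolate 22 (not isolated)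
Conditions: LiN(i-Pr)2, THF, −78 °C; MeI, −78 to 0 °C
Reagents that add atoms: iodomethane, CI
Why: Enolate alkylation at the ring-fusion carbon; a five–five bicyclic lactone can only be cis-fused, so the methyl group must take the angular position cis to the ring-fusion hydrogen. This sets the C2' quaternary centre from the existing C1' centre.

Step 16
Reactants: 23 (1S,5R)-1-methyl-3-oxabicyclo[3.3.0]octan-2-one
Product: 24 [(1S,2R)-2-(hydroxymethyl)-1-methylcyclopentyl]methanol
Conditions: LiAlH4, THF, 0 °C to rt
Reagents that add atoms: none
Why: Hydride reduction of the lactone to the diol prepares the transposition of the carbonyl to the other arm, so that the remaining methine (future C1') becomes enolisable.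

Step 17
Reactants: 24 [(1S,2R)-2-(hydroxymethyl)-1-methylcyclopentyl]methanol
Product: 26 (1R,5S)-5-methyl-3-oxabicyclo[3.3.0]octan-2-one, via lactol 25 (not isolated)
Conditions: TEMPO (0.2 equiv), PhI(OAc)2 (2.5 equiv), CH2Cl2, rt
Reagents that add atoms: none
Why: Oxoammonium oxidation is sensitive to steric hindrance, so the hydroxymethyl on the methine carbon should be oxidised before the neopentyl one; the aldehyde is trapped as the lactol and oxidised on to the transposed lactone (oxidative lactonisation). First attack at the neopentyl alcohol would return 23, which can be recycled through step 16.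

Step 18
Reactants: 26 (1R,5S)-5-methyl-3-oxabicyclo[3.3.0]octan-2-one
Product: 28 (1R,5S)-1,5-dimethyl-3-oxabicyclo[3.3.0]octan-2-one, via lithium enolate 27 (not isolated)
Conditions: LiN(i-Pr)2, THF, −78 °C; MeI, DMPU, −78 to 0 °C
Reagents that add atoms: iodomethane, CI
Why: Second enolate methylation; again only the cis-fused product can form, so the new methyl is cis to the first and C1' and C2' receive the relative configuration of the target. The absolute configuration derives from step 13.

Step 19
Reactants: 28 (1R,5S)-1,5-dimethyl-3-oxabicyclo[3.3.0]octan-2-one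
Product: 30 triisopropylsilyl (1R,2S)-1,2-dimethyl-2-{[(triisopropylsilyl)oxy]methyl}cyclopentane-1-carboxylate, via potassium hydroxy carboxylate 29 (not isolated)
Conditions: KOH, MeOH/H2O, 65 °C; evaporate to dryness; i-Pr3SiOTf (2.5 equiv), 2,6-lutidine, CH2Cl2, −20 °C to rt
Reagents that add atoms: potassium hydroxide, [K+].[OH-]; triisopropylsilyl trifluoromethanesulfonate, CC(C)[Si](OS(=O)(=O)C(F)(F)F)(C(C)C)C(C)C
Why: Saponification opens the lactone to a carboxylate salt that cannot relactonise, and exhaustive silylation caps the neopentyl hydroxyl as a silyl ether and the carboxylate as a silyl ester. The two one-carbon arms stay differentiated, which direct hydride reduction of 28 to the meso diol would destroy.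

Step 20
Reactants: 30 triisopropylsilyl (1R,2S)-1,2-dimethyl-2-{[(triisopropylsilyl)oxy]methyl}cyclopentane-1-carboxylate
Product: 31 [(1R,2S)-1,2-dimethyl-2-{[(triisopropylsilyl)oxy]methyl}cyclopentyl]methanol
Conditions: LiAlH4, THF, 0 °C to rt
Reagents that add atoms: none
Why: LiAlH4 reduces the silyl ester to the primary alcohol and leaves the hindered silyl ether untouched.

Step 21
Reactants: 31 [(1R,2S)-1,2-dimethyl-2-{[(triisopropylsilyl)oxy]methyl}cyclopentyl]methanol
Product: 32 {[(1S,2R)-2-(iodomethyl)-1,2-dimethylcyclopentyl]methoxy}tri(propan-2-yl)silane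
Conditions: I2, PPh3, imidazole, toluene, 80 °C
Reagents that add atoms: iodine, II
Why: Appel-type iodination: iodide displaces the alkoxyphosphonium group by SN2. The carbon is neopentyl, so heat is needed, and the bulky silyl ether on the neighbouring arm is a poor internal nucleophile.

Step 22
Reactants: 32 {[(1S,2R)-2-(iodomethyl)-1,2-dimethylcyclopentyl]methoxy}tri(propan-2-yl)silane; 17 2-[(2R)-6-methoxy-2,8-dimethyl-2H-chromen-2-yl]acetaldehyde
Product: 34 1-[(1S,2S)-1,2-dimethyl-2-{[(triisopropylsilyl)oxy]methyl}cyclopentyl]-3-[(2R)-6-methoxy-2,8-dimethyl-2H-chromen-2-yl]propan-2-ol (both carbinol epimers), via organolithium 33 (not isolated)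
Conditions: 32 (1.3 equiv), t-BuLi (2.7 equiv), Et2O/pentane, −78 °C; then 17, −78 °C; H2O
Reagents that add atoms: none
Why: Iodine–lithium exchange with two equivalents of t-BuLi is fast at −78 °C, and the primary organolithium should add to the aldehyde (1,2-addition) faster than it deprotonates it. The new carbinol centre forms as a mixture of epimers, which does not matter because it is oxidised in step 26.

Step 23
Reactants: 34 1-[(1S,2S)-1,2-dimethyl-2-{[(triisopropylsilyl)oxy]methyl}cyclopentyl]-3-[(2R)-6-methoxy-2,8-dimethyl-2H-chromen-2-yl]propan-2-ol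
Product: 35 1-[(1S,2S)-2-(hydroxymethyl)-1,2-dimethylcyclopentyl]-3-[(2R)-6-methoxy-2,8-dimethyl-2H-chromen-2-yl]propan-2-ol
Conditions: Bu4NF, THF, rt to 45 °C
Reagents that add atoms: none
Why: Fluoride-mediated desilylation frees the neopentyl primary alcohol; the secondary carbinol and the chromene are unaffected.

Step 24
Reactants: 35 1-[(1S,2S)-2-(hydroxymethyl)-1,2-dimethylcyclopentyl]-3-[(2R)-6-methoxy-2,8-dimethyl-2H-chromen-2-yl]propan-2-ol
Product: 37 (4aS,7aS)-3-{[(2R)-6-methoxy-2,8-dimethyl-2H-chromen-2-yl]methyl}-4a,7a-dimethylhexahydrocyclopenta[c]pyran-1(3H)-one (both C3 epimers), via lactol 36 (not isolated)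
Conditions: TEMPO (0.2 equiv), PhI(OAc)2 (2.5 equiv), CH2Cl2, rt
Reagents that add atoms: none
Why: Oxidative lactonisation of a 1,5-diol: the primary alcohol is oxidised in preference to the secondary one, the aldehyde closes to the lactol with the secondary hydroxyl, and the lactol is oxidised to the δ-lactone. The lactone holds the C2' carbonyl at the carboxyl level and masks the bridge carbinol.

Step 25
Reactants: 37 (4aS,7aS)-3-{[(2R)-6-methoxy-2,8-dimethyl-2H-chromen-2-yl]methyl}-4a,7a-dimethylhexahydrocyclopenta[c]pyran-1(3H)-one; 38 2-methylbut-3-yn-2-ol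
Product: 40 4-hydroxy-1-[(1S,2S)-2-{2-hydroxy-3-[(2R)-6-methoxy-2,8-dimethyl-2H-chromen-2-yl]propyl}-1,2-dimethylcyclopentyl]-4-methylpent-2-yn-1-one (both carbinol epimers), via dilithium alkynolate 39 (not isolated)
Conditions: 38 (3 equiv), n-BuLi (6 equiv), THF, −78 to 0 °C; then 37, −78 to −20 °C; aq. NH4Cl
Reagents that add atoms: none
Why: Addition of a lithium acetylide to a lactone; the tetrahedral lithium hemiketalate is stable at low temperature, so a single addition should occur and work-up releases the ynone and the bridge carbinol (in equilibrium with the cyclic hemiketal). Using the dianion of the unprotected alkynol avoids a later deprotection next to the sensitive ynone.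

Step 26
Reactants: 40 4-hydroxy-1-[(1S,2S)-2-{2-hydroxy-3-[(2R)-6-methoxy-2,8-dimethyl-2H-chromen-2-yl]propyl}-1,2-dimethylcyclopentyl]-4-methylpent-2-yn-1-one
Product: 41 4-hydroxy-1-[(1S,2S)-2-{3-[(2R)-6-methoxy-2,8-dimethyl-2H-chromen-2-yl]-2-oxopropyl}-1,2-dimethylcyclopentyl]-4-methylpent-2-yn-1-one
Conditions: Dess–Martin periodinane, NaHCO3, CH2Cl2, 0 °C
Reagents that add atoms: none
Why: Dess–Martin oxidation of the secondary carbinol to the bridge ketone; the tertiary alcohol cannot be oxidised. The absence of base avoids opening of the pyran ring and aldol or Michael reactions of the 1,5-diketone.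

Step 27
Reactants: 41 4-hydroxy-1-[(1S,2S)-2-{3-[(2R)-6-methoxy-2,8-dimethyl-2H-chromen-2-yl]-2-oxopropyl}-1,2-dimethylcyclopentyl]-4-methylpent-2-yn-1-one
Product: 42 (2Z)-4-hydroxy-1-[(1S,2S)-2-{3-[(2R)-6-methoxy-2,8-dimethyl-2H-chromen-2-yl]-2-oxopropyl}-1,2-dimethylcyclopentyl]-4-methylpent-2-en-1-one
Conditions: H2 (1 atm), Pd/CaCO3 poisoned with Pb(OAc)2 (Lindlar catalyst), quinoline, EtOAc, 0 °C
Reagents that add atoms: none
Why: Lindlar semihydrogenation adds hydrogen syn to the ynone and gives the (Z)-enone. The poisoned catalyst should spare the cis-disubstituted C3=C4 bond of the chromene, and the reaction is stopped after one equivalent of H2.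

## Compound list

1 | (R)-citramalic acid | OC(=O)[C@@](C)(CC(=O)O)O | starting material
2 | 2-[(4R)-2,2,4-trimethyl-5-oxo-1,3-dioxolan-4-yl]acetic acid | O=C1OC(C)(C)O[C@]1(C)CC(=O)O | intermediate
3 | (5R)-5-(2-hydroxyethyl)-2,2,5-trimethyl-1,3-dioxolan-4-one | O=C1OC(C)(C)O[C@]1(C)CCO | intermediate
4 | (5R)-2,2,5-trimethyl-5-{2-[(triisopropylsilyl)oxy]ethyl}-1,3-dioxolan-4-one | O=C1OC(C)(C)O[C@]1(C)CCO[Si](C(C)C)(C(C)C)C(C)C | intermediate
5 | (5R)-2,2,5-trimethyl-5-{2-[(triisopropylsilyl)oxy]ethyl}-1,3-dioxolan-4-ol (C4 epimers) | OC1OC(C)(C)O[C@]1(C)CCO[Si](C(C)C)(C(C)C)C(C)C | intermediate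
6 | dimethyl (1-diazo-2-oxopropyl)phosphonate | CC(=O)C(=[N+]=[N-])P(=O)(OC)OC | starting material
7 | (2R)-2-hydroxy-2-methyl-4-[(triisopropylsilyl)oxy]butanal | O=C[C@@](C)(CCO[Si](C(C)C)(C(C)C)C(C)C)O | intermediate
8 | (3R)-3-methyl-5-[(triisopropylsilyl)oxy]pent-1-yn-3-ol | C#C[C@@](C)(CCO[Si](C(C)C)(C(C)C)C(C)C)O | intermediate
9 | 4-methoxy-2-methylaniline | COc1ccc(N)c(C)c1 | starting material
10 | 2-iodo-4-methoxy-6-methylaniline | COc1cc(C)c(N)c(I)c1 | intermediate
11 | 2-iodo-4-methoxy-6-methylbenzenediazonium bromide | COc1cc(C)c([N+]#N)c(I)c1.[Br-] | intermediate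
12 | 1-bromo-2-iodo-4-methoxy-6-methylbenzene | COc1cc(C)c(Br)c(I)c1 | intermediate
13 | (3R)-1-(2-bromo-5-methoxy-3-methylphenyl)-3-methyl-5-[(triisopropylsilyl)oxy]pent-1-yn-3-ol | COc1cc(C)c(Br)c(c1)C#C[C@@](C)(CCO[Si](C(C)C)(C(C)C)C(C)C)O | intermediate
14 | (1Z,3R)-1-(2-bromo-5-methoxy-3-methylphenyl)-3-methyl-5-[(triisopropylsilyl)oxy]pent-1-en-3-ol | COc1cc(C)c(Br)c(c1)/C=C\[C@@](C)(CCO[Si](C(C)C)(C(C)C)C(C)C)O | intermediate
15 | (2R)-6-methoxy-2,8-dimethyl-2-{2-[(triisopropylsilyl)oxy]ethyl}-2H-chromene | COc1cc(C)c2c(c1)C=C[C@@](C)(CCO[Si](C(C)C)(C(C)C)C(C)C)O2 | intermediate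
16 | 2-[(2R)-6-methoxy-2,8-dimethyl-2H-chromen-2-yl]ethanol | COc1cc(C)c2c(c1)C=C[C@@](C)(CCO)O2 | intermediate
17 | 2-[(2R)-6-methoxy-2,8-dimethyl-2H-chromen-2-yl]acetaldehyde | COc1cc(C)c2c(c1)C=C[C@@](C)(CC=O)O2 | intermediate
18 | cis-cyclopentane-1,2-dicarboxylic anhydride (meso) | O=C1OC(=O)[C@@H]2CCC[C@H]12 | starting material
19 | (1R,2S)-2-(methoxycarbonyl)cyclopentane-1-carboxylic acid | OC(=O)[C@@H]1CCC[C@@H]1C(=O)OC | intermediate
20 | methyl (1S,2R)-2-(hydroxymethyl)cyclopentane-1-carboxylate | OC[C@@H]1CCC[C@@H]1C(=O)OC | intermediate
21 | (1S,5R)-3-oxabicyclo[3.3.0]octan-2-one | O=C1OC[C@@H]2CCC[C@H]12 | intermediate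
22 | lithium enolate of 21 | [Li+].[O-]C1=C2CCC[C@H]2CO1 | intermediate
23 | (1S,5R)-1-methyl-3-oxabicyclo[3.3.0]octan-2-one | O=C1OC[C@@H]2CCC[C@]12C | intermediate
24 | [(1S,2R)-2-(hydroxymethyl)-1-methylcyclopentyl]methanol | OC[C@@H]1CCC[C@]1(C)CO | intermediate
25 | (1R,5S)-5-methyl-3-oxabicyclo[3.3.0]octan-2-ol (C2 epimers) | OC1[C@@H]2CCC[C@]2(C)CO1 | intermediate
26 | (1R,5S)-5-methyl-3-oxabicyclo[3.3.0]octan-2-one | O=C1[C@@H]2CCC[C@]2(C)CO1 | intermediate
27 | lithium enolate of 26 | [Li+].[O-]C1=C2CCC[C@]2(C)CO1 | intermediate
28 | (1R,5S)-1,5-dimethyl-3-oxabicyclo[3.3.0]octan-2-one | O=C1[C@]2(C)CCC[C@]2(C)CO1 | intermediate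
29 | potassium (1R,2S)-2-(hydroxymethyl)-1,2-dimethylcyclopentane-1-carboxylate | [K+].[O-]C(=O)[C@]1(C)CCC[C@]1(C)CO | intermediate
30 | triisopropylsilyl (1R,2S)-1,2-dimethyl-2-{[(triisopropylsilyl)oxy]methyl}cyclopentane-1-carboxylate | CC(C)[Si](C(C)C)(C(C)C)OC(=O)[C@]1(C)CCC[C@]1(C)CO[Si](C(C)C)(C(C)C)C(C)C | intermediate
31 | [(1R,2S)-1,2-dimethyl-2-{[(triisopropylsilyl)oxy]methyl}cyclopentyl]methanol | OC[C@]1(C)CCC[C@]1(C)CO[Si](C(C)C)(C(C)C)C(C)C | intermediate
32 | {[(1S,2R)-2-(iodomethyl)-1,2-dimethylcyclopentyl]methoxy}tri(propan-2-yl)silane | IC[C@]1(C)CCC[C@]1(C)CO[Si](C(C)C)(C(C)C)C(C)C | intermediate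
33 | {[(1R,2S)-1,2-dimethyl-2-{[(triisopropylsilyl)oxy]methyl}cyclopentyl]methyl}lithium | [Li]C[C@]1(C)CCC[C@]1(C)CO[Si](C(C)C)(C(C)C)C(C)C | intermediate
34 | 1-[(1S,2S)-1,2-dimethyl-2-{[(triisopropylsilyl)oxy]methyl}cyclopentyl]-3-[(2R)-6-methoxy-2,8-dimethyl-2H-chromen-2-yl]propan-2-ol (carbinol epimers) | COc1cc(C)c2c(c1)C=C[C@@](C)(CC(O)C[C@]1(C)CCC[C@]1(C)CO[Si](C(C)C)(C(C)C)C(C)C)O2 | intermediate
35 | 1-[(1S,2S)-2-(hydroxymethyl)-1,2-dimethylcyclopentyl]-3-[(2R)-6-methoxy-2,8-dimethyl-2H-chromen-2-yl]propan-2-ol (carbinol epimers) | COc1cc(C)c2c(c1)C=C[C@@](C)(CC(O)C[C@]1(C)CCC[C@]1(C)CO)O2 | intermediate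
36 | (4aS,7aS)-3-{[(2R)-6-methoxy-2,8-dimethyl-2H-chromen-2-yl]methyl}-4a,7a-dimethyloctahydrocyclopenta[c]pyran-1-ol (epimers at C1 and C3) | COc1cc(C)c2c(c1)C=C[C@@](C)(CC1C[C@]3(C)CCC[C@]3(C)C(O)O1)O2 | intermediate
37 | (4aS,7aS)-3-{[(2R)-6-methoxy-2,8-dimethyl-2H-chromen-2-yl]methyl}-4a,7a-dimethylhexahydrocyclopenta[c]pyran-1(3H)-one (C3 epimers) | COc1cc(C)c2c(c1)C=C[C@@](C)(CC1C[C@]3(C)CCC[C@]3(C)C(=O)O1)O2 | intermediate
38 | 2-methylbut-3-yn-2-ol | CC(C)(O)C#C | starting material
39 | dilithium 2-methylbut-3-yn-1-id-2-olate | [Li+].[Li+].CC(C)([O-])C#[C-] | intermediate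
40 | 4-hydroxy-1-[(1S,2S)-2-{2-hydroxy-3-[(2R)-6-methoxy-2,8-dimethyl-2H-chromen-2-yl]propyl}-1,2-dimethylcyclopentyl]-4-methylpent-2-yn-1-one (carbinol epimers) | COc1cc(C)c2c(c1)C=C[C@@](C)(CC(O)C[C@]1(C)CCC[C@]1(C)C(=O)C#CC(C)(C)O)O2 | intermediate
41 | 4-hydroxy-1-[(1S,2S)-2-{3-[(2R)-6-methoxy-2,8-dimethyl-2H-chromen-2-yl]-2-oxopropyl}-1,2-dimethylcyclopentyl]-4-methylpent-2-yn-1-one | COc1cc(C)c2c(c1)C=C[C@@](C)(CC(=O)C[C@]1(C)CCC[C@]1(C)C(=O)C#CC(C)(C)O)O2 | intermediate
42 | (2Z)-4-hydroxy-1-[(1S,2S)-2-{3-[(2R)-6-methoxy-2,8-dimethyl-2H-chromen-2-yl]-2-oxopropyl}-1,2-dimethylcyclopentyl]-4-methylpent-2-en-1-one | COc1cc(C)c2c(c1)C=C[C@@](C)(CC(=O)C[C@]1(C)CCC[C@]1(C)C(=O)/C=C\C(C)(C)O)O2 | target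

## Step count and least certain steps

Total step count: 27. Longest linear sequence: 16 steps, from 1 through steps 1 to 5, 8 to 12 and 22 to 27. The ring C branch from 18 runs 15 steps (13 to 27), and the arene branch from 9 joins at step 8.

Step 10 (key step). Oxidative addition into the doubly ortho-substituted bromide may be slow, so that reduction of the C–Br bond competes. The tertiary palladium alkoxide may also lose its vinyl group by β-carbon elimination, or the tertiary allylic alcohol may dehydrate on prolonged heating. The fallback sets out from 8 and returns at 15, and it changes the order of bond formation. The tertiary alkoxide of 8 (t-BuONa, toluene) is arylated without metal by (4-methoxy-2-methylphenyl)(2,4,6-trimethoxyphenyl)iodonium tosylate F1, which is made in one pot from 1-iodo-4-methoxy-2-methylbenzene, 1,3,5-trimethoxybenzene, mCPBA and TsOH. This gives the aryl propargyl ether F2 with O1–C8a in place and C2 untouched. PtCl4-catalysed hydroarylation of the alkyne at the one free ortho position then closes ring B at C4–C4a to give 15. Thermal rearrangement of F2 is avoided because it would break the C2–O bond.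

Step 21. Displacement at a neopentyl carbon flanked by two quaternary centres may be too slow, and the neighbouring ether oxygen may attack the activated carbon with loss of the silyl group, closing a tetrahydrofuran. The fallback sets out from 30 and returns at 32 by a radical path with no substitution at the neopentyl carbon. Mild hydrolysis of the silyl ester (K2CO3, MeOH/H2O) gives acid F3. Oxalyl chloride gives acid chloride F4, and Me3SiCHN2 gives diazoketone F5. Wolff rearrangement (AgO2CPh, Et3N, THF/H2O), which proceeds with retention in the migrating carbon, gives the homologous acid F6. Decarboxylative iodination (PhI(OAc)2, I2, light) then gives 32.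

Step 22. The hindered organolithium may act as a base, so that enolisation of 17, followed by expulsion of the phenoxide and opening of ring B, competes with addition. The fallback sets out from 17 and returns at 34 without a strongly basic organometallic. Pinnick oxidation gives acid F7, and 2,2'-dipyridyl disulfide/PPh3 gives the S-2-pyridyl thioester F8. Nickel-catalysed reductive coupling of F8 with 32 (NiCl2(MeOCH2CH2OMe), 4,4'-di-tert-butyl-2,2'-bipyridine, Mn, DMA) gives ketone F9, and NaBH4 reduces it to 34.

Step 25. Addition to a carbonyl flanked by two quaternary carbons may stall, the hemiketalate may collapse early and take up a second acetylide, or the product may rest as a hemiketal that resists oxidation in step 26. The fallback sets out from 37 and returns at 41. i-Bu2AlH at −78 °C reduces 37 to lactol 36, whose open hydroxy aldehyde form takes up 39 to give triol F10. Dess–Martin oxidation of both secondary carbinols gives 41.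

Step 27. Hydrogenation may run on to the saturated ketone, the (Z)-enone may isomerise to (E), or the C3=C4 bond of ring B may be touched. The fallback sets out from 37 and returns at 42, so that the enone is made by oxidation and not by hydrogenation. 37 is taken through 36 to F10 as above. The isolated, non-conjugated triple bond of F10 is semihydrogenated over the same poisoned catalyst to the (Z)-triol F11, where over-reduction is slower. Dess–Martin oxidation of both secondary carbinols then gives 42.

## Further compounds

F1 | step 10 | (4-methoxy-2-methylphenyl)(2,4,6-trimethoxyphenyl)iodonium 4-methylbenzenesulfonate | COc1ccc([I+]c2c(OC)cc(OC)cc2OC)c(C)c1.Cc1ccc(cc1)S(=O)(=O)[O-]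
F2 | step 10 | {[(3R)-3-(4-methoxy-2-methylphenoxy)-3-methylpent-4-yn-1-yl]oxy}tri(propan-2-yl)silane | C#C[C@@](C)(CCO[Si](C(C)C)(C(C)C)C(C)C)Oc1ccc(OC)cc1C
F3 | step 21 | (1R,2S)-1,2-dimethyl-2-{[(triisopropylsilyl)oxy]methyl}cyclopentane-1-carboxylic acid | OC(=O)[C@]1(C)CCC[C@]1(C)CO[Si](C(C)C)(C(C)C)C(C)C
F4 | step 21 | (1R,2S)-1,2-dimethyl-2-{[(triisopropylsilyl)oxy]methyl}cyclopentane-1-carbonyl chloride | ClC(=O)[C@]1(C)CCC[C@]1(C)CO[Si](C(C)C)(C(C)C)C(C)C
F5 | step 21 | 2-diazo-1-[(1R,2S)-1,2-dimethyl-2-{[(triisopropylsilyl)oxy]methyl}cyclopentyl]ethan-1-one | [N-]=[N+]=CC(=O)[C@]1(C)CCC[C@]1(C)CO[Si](C(C)C)(C(C)C)C(C)C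
F6 | step 21 | 2-[(1S,2S)-1,2-dimethyl-2-{[(triisopropylsilyl)oxy]methyl}cyclopentyl]acetic acid | OC(=O)C[C@]1(C)CCC[C@]1(C)CO[Si](C(C)C)(C(C)C)C(C)C
F7 | step 22 | 2-[(2R)-6-methoxy-2,8-dimethyl-2H-chromen-2-yl]acetic acid | COc1cc(C)c2c(c1)C=C[C@@](C)(CC(=O)O)O2
F8 | step 22 | S-(pyridin-2-yl) 2-[(2R)-6-methoxy-2,8-dimethyl-2H-chromen-2-yl]ethanethioate | COc1cc(C)c2c(c1)C=C[C@@](C)(CC(=O)Sc1ccccn1)O2
F9 | step 22 | 1-[(1S,2S)-1,2-dimethyl-2-{[(triisopropylsilyl)oxy]methyl}cyclopentyl]-3-[(2R)-6-methoxy-2,8-dimethyl-2H-chromen-2-yl]propan-2-one | COc1cc(C)c2c(c1)C=C[C@@](C)(CC(=O)C[C@]1(C)CCC[C@]1(C)CO[Si](C(C)C)(C(C)C)C(C)C)O2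
F10 | step 25 | 1-[(1S,2S)-2-{2-hydroxy-3-[(2R)-6-methoxy-2,8-dimethyl-2H-chromen-2-yl]propyl}-1,2-dimethylcyclopentyl]-4-methylpent-2-yne-1,4-diol (carbinol epimers) | COc1cc(C)c2c(c1)C=C[C@@](C)(CC(O)C[C@]1(C)CCC[C@]1(C)C(O)C#CC(C)(C)O)O2
F11 | step 27 | (2Z)-1-[(1S,2S)-2-{2-hydroxy-3-[(2R)-6-methoxy-2,8-dimethyl-2H-chromen-2-yl]propyl}-1,2-dimethylcyclopentyl]-4-methylpent-2-ene-1,4-diol (carbinol epimers) | COc1cc(C)c2c(c1)C=C[C@@](C)(CC(O)C[C@]1(C)CCC[C@]1(C)C(O)/C=C\C(C)(C)O)O2
A1 | alternative 1 | (3R)-3-methyl-4,5,6,7-tetrahydrocyclopenta[c]pyran-1(3H)-one | C[C@@H]1CC2=C(CCC2)C(=O)O1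
A2 | alternative 1 | chloromethyl (trimethylsilyl)methyl sulfide | C[Si](C)(C)CSCCl
A3 | alternative 1 | parent thiocarbonyl ylide | C=[S+][CH2-]
A4 | alternative 1 | thiolane-fused tricyclic δ-lactone (3R; CH2–S–CH2 bridge on the cis ring-fusion carbons) | C[C@@H]1C[C@]23CCC[C@]2(CSC3)C(=O)O1
A5 | alternative 2 | (6S,7S,10R)-7-isopropyl-10-methyl-1,5-dioxaspiro[5.5]undec-2-en-4-one | C[C@@H]1CC[C@@H](C(C)C)[C@@]2(C1)OC=CC(=O)O2
A6 | alternative 2 | 1,2-dimethylcyclopentene | CC1=C(C)CCC1
A7 | alternative 2 | methyl 2-[(1S,2S)-2-formyl-1,2-dimethylcyclopentyl]acetate | COC(=O)C[C@]1(C)CCC[C@]1(C)C=O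
A8 | alternative 3 | tert-butyl{2-[(1R,2S,6S)-2,6-dimethyl-7-oxabicyclo[4.1.0]heptan-2-yl]ethoxy}dimethylsilane (epoxide oxygen cis to the silyloxyethyl arm) | C[C@]12CCC[C@@](C)(CCO[Si](C)(C)C(C)(C)C)[C@H]1O2
A9 | alternative 3 | methylaluminum bis(4-bromo-2,6-di-tert-butylphenoxide) | C[Al](Oc1c(cc(Br)cc1C(C)(C)C)C(C)(C)C)Oc1c(cc(Br)cc1C(C)(C)C)C(C)(C)C
A10 | alternative 3 | (1S,2S)-2-(2-{[tert-butyl(dimethyl)silyl]oxy}ethyl)-1,2-dimethylcyclopentane-1-carbaldehyde | CC(C)(C)[Si](C)(C)OCC[C@]1(C)CCC[C@]1(C)C=O
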